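Conventions: iridoid numbering is used (C1 acetal, O2, C3=C4, C5/C9 ring fusion, C6, C7, C8, C10 = CH2 on C8, C11 = carbon on C4), and β means the face carrying H‑9.

Reading of the target SMILES: 1β‑O‑isovaleryl, 5β‑OH, 7β‑OAc, 8α‑OH with 8β‑CH2Cl, 9β‑H, and an (R) side‑chain centre.

Assumption: (+)-genipin (gardenia‑derived, sold in bulk) and (R)‑2‑hydroxy‑3‑methylbutanoic acid are accepted as commercial chiral starting materials.

## Retrosynthetic overview

1. The target comes from three late O‑acylations ordered by reactivity (primary C11‑OH, then secondary C7‑OH, then C1 by silyl→acyl exchange) on a 1‑O‑TBS tetraol chlorohydrin.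
2. The tetraol comes from global DIBAL reduction of a 4‑CO2Me/7,8‑diacetate. Its C5–O bond comes from photoredox C5–H abstraction and oxidation, captured by the cis‑1,3 7β‑acetate (key step).
3. The 7β‑OAc/8α‑OAc/10‑Cl triad comes from an AcCl‑triggered acetoxonium relay on a 7β,8β‑epoxy‑10‑acetate, with inversion at C8.
4. The epoxide comes from convex‑face epoxidation of protected genipin. The side chain comes from (R)‑2‑hydroxyisovaleric acid and isovaleryl chloride.
5. Ring order: the cyclopenta[c]pyran core is bought intact. Only transient rings are made and opened (oxirane, then 1,3‑dioxolan‑2‑ylium, then 1,3‑dioxan‑2‑ylium).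

## Route

**Step 1**
Reactants: 1, (+)-genipin
Product: 2, 10‑O‑acetylgenipin
Conditions: AcCl (1.05 equiv), 2,4,6‑collidine, CH2Cl2, −78 °C
Reagents that add atoms: acetyl chloride, CC(=O)Cl
Why: Kinetically selective O‑acetylation, because the unhindered primary allylic 10‑OH outcompetes the C1 lactol OH at low temperature with a weak base; no stereocentre is touched.

**Step 2**
Reactants: 2
Product: 3, 10‑O‑acetyl‑1β‑O‑TBS‑genipin
Conditions: TBSCl, imidazole, DMF, 0 °C → rt
Reagents that add atoms: TBSCl, CC(C)(C)[Si](C)(C)Cl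
Why: Lactol silylation traps the equatorial 1β‑anomer in which genipin exists, and the conjugated ester keeps the pyran closed, so C1 is retained.

**Step 3**
Reactants: 3
Product: 4, 7β,8β‑epoxide of 3
Conditions: m‑CPBA, NaHCO3, CH2Cl2, 0 °C → rt
Reagents that add atoms: m‑CPBA, OOC(=O)c1cccc(Cl)c1
Why: Prilezhaev epoxidation, in which only C7=C8 is nucleophilic (C3=C4 is a vinylogous carbonate) and the peracid approaches the convex β face (syn to H‑5/H‑9) of the cis‑fused bicycle, setting the C7–O bond β.

**Step 4**
Reactants: 4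
Product: 5, methyl 7β,8α‑diacetoxy‑10‑chloro‑1β‑(TBSO)‑irid‑3‑en‑11‑oate (5β‑H, 9β‑H, CH2Cl β)
Conditions: AcCl (2 equiv), ZnCl2 (10 mol %), CH2Cl2, −40 → 0 °C
Reagents that add atoms: acetyl chloride, CC(=O)Cl
Why: Proposed new method: AcCl/ZnCl2 O‑acylates the strained oxirane oxygen (which becomes the 7β‑OAc); the C8–O bond is then displaced from the α face by the carbonyl oxygen of the 10‑acetate (5‑exo anchimeric assistance, clean inversion at C8) to give a spiro 1,3‑dioxolan‑2‑ylium ion that chloride opens by SN2 at primary C10, leaving 8α‑OAc and 10‑Cl (O7 is already capped, so no orthoester scrambling occurs); the closest known reaction types are Lewis‑acid acylative cleavage of epoxides with acyl chlorides, neighbouring‑ester opening of 2,3‑epoxy esters, and chloride opening of acetoxonium ions generated from cyclic orthoacetates.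

**Step 5 (key step)**
Reactants: 5
Product: 6, 5β‑hydroxy derivative of 5
Conditions: Ir(p‑F‑ppy)3 (2 mol %), N‑acetoxyphthalimide (2 equiv), HFIP (5 equiv), t‑BuCN, 450 nm LEDs, 25 °C; then pH 7 buffer/THF
Reagents that add atoms: water, O
Why: Proposed new method: excited Ir(III) reduces N‑acetoxyphthalimide to CH3•, which abstracts the weakest C–H (tertiary allylic C5–H); Ir(IV) oxidises the allyl radical to the C5/C3‑delocalised cation, which is captured only at C5 and only on the β face by the carbonyl oxygen of the cis‑1,3 7β‑acetate (six‑membered 1,3‑dioxan‑2‑ylium, whereas α‑capture by the 8α‑acetate would force a trans‑fused 5/6 system onto the half‑chair dihydropyran and is reversible), and water opens the acetoxonium to 5β‑OH/7β‑OAc (any 5‑OAc/7‑OH isomer converges in step 6); the closest known reaction types are photoredox HAT/oxidative radical‑polar crossover C(sp3)–H functionalisation and Woodward‑type acetoxonium hydrolysis.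

**Step 6**
Reactants: 6
Product: 7, 10‑chloro‑1β‑(TBSO)‑irid‑3‑ene‑5β,7β,8α,11‑tetraol
Conditions: DIBAL‑H (9 equiv), CH2Cl2, −78 → −20 °C; Rochelle salt
Reagents that add atoms: none
Why: DIBAL ester reduction takes the vinylogous ester to the C11 allylic alcohol and removes both relay acetates, while the C–Cl bond, silyl acetal and enol ether are inert and no stereocentre changes.

**Step 7**
Reactants: 8, (R)‑2‑hydroxy‑3‑methylbutanoic acid
Product: 9, (R)‑3‑methyl‑2‑(3‑methylbutanoyloxy)butanoic acid
Conditions: isovaleryl chloride (1.2 equiv), pyridine, CH2Cl2, 0 °C → rt; aq. work‑up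
Reagents that add atoms: isovaleryl chloride, CC(C)CC(=O)Cl
Why: Simple O‑acylation of an α‑hydroxy acid in which the C–O bond at the stereocentre is not broken, so the purchased (R) configuration is kept.

**Step 8**
Reactants: 7 and 9
Product: 10, 11‑O‑[(R)‑2‑isovaleryloxy‑isovaleryl] derivative of 7
Conditions: 9 (1.05 equiv), EDC·HCl, DMAP (0.2 equiv), CH2Cl2, −10 °C
Reagents that add atoms: none (9 is a numbered reactant)
Why: Steglich esterification, in which the doubly branched acyl donor reacts only with the single primary (allylic) OH and leaves the hindered secondary C7‑OH and the two tertiary OH groups untouched.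

**Step 9**
Reactants: 10
Product: 11, 7β‑O‑acetyl derivative of 10
Conditions: Ac2O (1.5 equiv), pyridine, DMAP (cat.), CH2Cl2, 0 °C
Reagents that add atoms: acetic anhydride, CC(=O)OC(C)=O
Why: Standard acetylation of the only remaining non‑tertiary hydroxyl; 5‑OH and 8‑OH do not react under these conditions.

**Step 10**
Reactants: 11
Product: 12, volvaltrate B
Conditions: isovaleric anhydride (3 equiv), TBAF (1.1 equiv, slow addition), THF, −20 °C
Reagents that add atoms: isovaleric anhydride, CC(C)CC(=O)OC(=O)CC(C)C
Why: Fluoride‑mediated silyl→acyl exchange acylates the lactolate as it is released, so the fragile free aglycone never accumulates and carboxylate buffering protects the chlorohydrin; the equatorial 1β‑ester (H‑1/H‑9 trans‑diaxial) forms under substrate control, as in genipin esters.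

## Compound list

| No. | Name | SMILES | Role |
|---|---|---|---|
| 1 | (+)-Genipin (1β‑OH, 5β‑H, 9β‑H) | `OCC1=CC[C@@H]2C(C(=O)OC)=CO[C@@H](O)[C@H]12` | starting material |
| 2 | 10‑O‑Acetylgenipin | `CC(=O)OCC1=CC[C@@H]2C(C(=O)OC)=CO[C@@H](O)[C@H]12` | intermediate |
| 3 | 10‑O‑Acetyl‑1β‑O‑TBS‑genipin | `CC(=O)OCC1=CC[C@@H]2C(C(=O)OC)=CO[C@@H](O[Si](C)(C)C(C)(C)C)[C@H]12` | intermediate |
| 4 | 7β,8β‑Epoxide of 3 | `CC(=O)OC[C@]12O[C@H]1C[C@@H]3C(C(=O)OC)=CO[C@@H](O[Si](C)(C)C(C)(C)C)[C@H]23` | intermediate |
| 5 | 7β,8α‑Diacetoxy‑10‑chloro‑1β‑OTBS methyl ester | `CC(=O)O[C@H]1C[C@@H]2C(C(=O)OC)=CO[C@@H](O[Si](C)(C)C(C)(C)C)[C@@H]2[C@@]1(OC(C)=O)CCl` | intermediate |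
| 6 | 5β‑Hydroxy derivative of 5 | `CC(=O)O[C@H]1C[C@]2(O)C(C(=O)OC)=CO[C@@H](O[Si](C)(C)C(C)(C)C)[C@@H]2[C@@]1(OC(C)=O)CCl` | intermediate |
| 7 | 10‑Chloro‑1β‑OTBS‑5β,7β,8α,11‑tetraol | `O[C@H]1C[C@]2(O)C(CO)=CO[C@@H](O[Si](C)(C)C(C)(C)C)[C@@H]2[C@@]1(O)CCl` | intermediate |
| 8 | (R)‑2‑Hydroxy‑3‑methylbutanoic acid | `OC(=O)[C@H](O)C(C)C` | starting material |
| 9 | (R)‑3‑Methyl‑2‑(3‑methylbutanoyloxy)butanoic acid | `OC(=O)[C@H](OC(=O)CC(C)C)C(C)C` | intermediate |
| 10 | 11‑O‑Acylated triol | `O[C@H]1C[C@]2(O)C(COC(=O)[C@H](OC(=O)CC(C)C)C(C)C)=CO[C@@H](O[Si](C)(C)C(C)(C)C)[C@@H]2[C@@]1(O)CCl` | intermediate |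
| 11 | 7‑O‑Acetyl‑11‑O‑acyl‑1β‑OTBS compound | `CC(=O)O[C@H]1C[C@]2(O)C(COC(=O)[C@H](OC(=O)CC(C)C)C(C)C)=CO[C@@H](O[Si](C)(C)C(C)(C)C)[C@@H]2[C@@]1(O)CCl` | intermediate |
| 12 | Volvaltrate B | `CC(=O)O[C@H]1C[C@]2(O)C(COC(=O)[C@H](OC(=O)CC(C)C)C(C)C)=CO[C@@H](OC(=O)CC(C)C)[C@@H]2[C@@]1(O)CCl` | target |

## Step count and risks

Total steps: 10. Longest linear sequence: 9 (steps 1–6 and 8–10).

The three steps most likely to fail:

1. **Step 5 (new photoredox C5–H oxygenation).**
   - Risks: HAT at other sites, methyl radical addition to C3=C4, and E1 loss of H‑6 from the cation.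
   - Fallback (known chemistry, directed rather than undirected HAT): cleave the secondary acetate of 5 selectively with K2CO3/MeOH at 0 °C and convert the 7β‑OH to its N‑(2,2,2‑trifluoroethyl)carbamate.
   - Then run the Hofmann–Löffler–Freytag 1,3‑diol sequence: N‑bromination with AcOBr, hν/CBr4 for 1,6‑HAT bromination at C5, Ag2CO3 cyclisation, and aqueous AcOH to give the 5β,7β‑cyclic carbonate.
   - The carbonate is removed in the existing DIBAL step.

2. **Step 4 (new AcCl acetoxonium relay).**
   - Risks: direct chloride attack on the epoxide, hydride‑shift rearrangement to the C7 ketone, and loss of the C1 silyl acetal.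
   - Fallback (known chemistry, O‑8 brought in from outside): make 10‑chloro‑10‑deoxy‑1‑O‑TBS‑genipin (NCS/Me2S, then TBSCl) and treat it with NBS/H2O. The bromonium forms on the convex face and water adds at tertiary C8 from the α face, giving 7β‑Br/8α‑OH.
   - K2CO3 then gives the 7α,8α‑epoxide, and CsOAc/AcOH in DMF opens it at C7 from the β face to give 7β‑OAc/8α‑OH/10‑Cl.

3. **Step 10 (late C1 silyl→isovaleryl exchange).**
   - Risks: decomposition of the transient electron‑rich lactol, anomer mixtures, and chlorohydrin closure to the epoxide.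
   - Fallback (avoids any late lactol): replace the methyl ester by an allyl ester at the genipin stage and install the 1‑O‑isovalerate early.
   - After the C7/C8/C5 chemistry, remove the allyl group with Pd(0) and reduce only C11 through the mixed anhydride (i‑BuOCOCl/NMM, then NaBH4), which spares the other esters.
   - Finish by esterifying C11‑OH with 9.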